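**Plan**

- Carotenoid numbering is used; primed locants run from the central C15=C15' bond to the CH2OH carbon C8'. The enabling feature is the terminal diene C12'=C11'–C10'=C9'(CH3) next to C8': C12' and C9' are read as former carbonyl carbons (aldehyde, methyl ketone) and C11'–C10' as acetylene. The only ring, the cyclohexene C1–C6, comes with α-ionone.
- Retrosynthetic cuts, in order: the C3–O silyl group and the C8' oxidation level; the diene back to an E-ene-1,4-diol and a yne-diol; C12'–C11' and C10'–C9' to a C25 aldehyde, ethynylmagnesium bromide and 1,1-dimethoxypropan-2-one; C11=C12 (Wittig) to a C15 phosphonium salt and a C10 dial; C9–C10 (vinyl Grignard); C3–O back to α-ionone.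
- Forward: no ring is formed. The chain grows C13 → C15 → C25 → C30, the diene is unveiled by trans-reduction and titanium-mediated double deoxygenation, and C8' is brought to the alcohol.
- Stereochemistry: C6 comes from racemic α-ionone and C3 from hydride reduction of the 3-ketone (trans epimer separated); one lipase kinetic resolution fixes both as (3R,6R). Alkene geometry comes from the all-E dial, Wittig plus iodine equilibration, LiAlH4 trans-hydroalumination, and thermodynamically controlled E,E-diene and E-enal formation.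

Key step: step 10

Assumption: lipase PS is taken to acylate the (3S,6S) enantiomer of the trans alcohol, whose carbinol centre has the spatial sense of the fast-reacting alcohols of the β-ring series, so the (3R,6R) alcohol is recovered; were the preference reversed, the acetate would be the (3R,6R) compound and would be methanolysed (K2CO3, MeOH) to the same alcohol.

Step 1
Reactants: 1 α-ionone (racemic)
Product: 2 α-ionone ethylene ketal (racemic)
Conditions: HOCH2CH2OH, HC(OEt)3, cat. p-TsOH·H2O, rt
Reagents that add atoms: ethylene glycol, OCCO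
Why: Acid-catalysed ketalisation with the orthoformate as water scavenger masks the side-chain enone so that the ring ketone made next can be reduced alone, and the mild conditions leave the C4=C5 alkene in place.

Step 2
Reactants: 2 α-ionone ethylene ketal
Product: 3 3-oxo-α-ionone ethylene ketal (racemic)
Conditions: t-BuOOH (70% aq.), Rh2(cap)4 (dirhodium tetracaprolactamate, 1 mol %), K2CO3, CH2Cl2, rt
Reagents that add atoms: tert-butyl hydroperoxide, CC(C)(C)OO
Why: Radical allylic C–H oxidation by tert-butylperoxyl radicals converts the only ring allylic CH2 (C3) into the enone carbonyl, while C6–H, wedged between the quaternary C1 and the C5 methyl, is expected to react more slowly.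

Step 3
Reactants: 3 3-oxo-α-ionone ethylene ketal
Product: 4 rac-(3R*,6R*)-3-hydroxy-α-ionone ethylene ketal (3,6-trans)
Conditions: i-Bu2AlH, CH2Cl2, −78 °C; aq. potassium sodium tartrate; chromatography (trans from cis)
Reagents that add atoms: none
Why: 1,2-Hydride reduction of the ring enone creates C3 with the ketal inert; the axial C1 methyl and the C6 side chain shield opposite faces to a similar degree, so both carbinol epimers are expected and the 3,6-trans racemate is taken by chromatography, which fixes the relative configuration of C3 and C6.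

Step 4
Reactants: 4 rac-(3R*,6R*)-3-hydroxy-α-ionone ethylene ketal
Product: 5 (3R,6R)-3-hydroxy-α-ionone ethylene ketal
Conditions: lipase PS (Burkholderia cepacia), vinyl acetate, t-BuOMe, rt, to just past half conversion; chromatography
Reagents that add atoms: none
Why: Lipase-catalysed irreversible transesterification is a kinetic resolution in which the enzyme should acylate the (3S,6S) alcohol much faster, so the untouched (3R,6R) enantiomer is recovered enantiopure once conversion passes one half, which sets the absolute configuration at C3 and C6 together.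

Step 5
Reactants: 5 (3R,6R)-3-hydroxy-α-ionone ethylene ketal
Product: 6 (3R,6R)-3-hydroxy-α-ionone
Conditions: PPTS, acetone/H2O, rt
Reagents that add atoms: water, O
Why: Hydrolysis of an allylic dioxolane is fast under buffered acid, at which the secondary ring allylic alcohol should not ionise, so C3 keeps its configuration.

Step 6
Reactants: 6 (3R,6R)-3-hydroxy-α-ionone; 7 vinylmagnesium bromide
Product: 8 (3R,6R)-3-hydroxy-9-vinyl-α-ionol (C9 epimers)
Conditions: CH2=CHMgBr (3 equiv), THF, −20 → 0 °C; aq. NH4Cl
Reagents that add atoms: none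
Why: 1,2-Grignard addition to the methyl ketone forms C9–C10, a standard transformation of ionones; the first equivalent is consumed by the hydroxyl proton, and the C9 carbinol centre is left uncontrolled because the next step destroys it.

Step 7
Reactants: 8 (3R,6R)-3-hydroxy-9-vinyl-α-ionol
Product: 9 (3R,6R)-3-hydroxy-α-ionylideneethyl triphenylphosphonium bromide (9E)
Conditions: Ph3P·HBr, CH2Cl2, 0 °C → rt; crystallisation from EtOAc
Reagents that add atoms: triphenylphosphine hydrobromide, Br.c1ccc(cc1)P(c1ccccc1)c1ccccc1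
Why: SN1' substitution in which the tertiary bis-allylic carbinol ionises to a pentadienyl cation that triphenylphosphine captures at the primary terminus C11, the classical way to C15 Wittig salts; the secondary ring alcohol is far harder to ionise, and crystallisation should enrich the 9E salt.

Step 8
Reactants: 9 (3R,6R)-3-hydroxy-α-ionylideneethyl triphenylphosphonium bromide; 10 (2E,4E,6E)-2,7-dimethylocta-2,4,6-trienedial
Product: 13 (3R,6R)-3-hydroxy-12'-apo-ε-caroten-12'-al (all-E), via phosphorus ylide 11 (not isolated), via 11Z aldehyde 12 (not isolated)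
Conditions: NaOMe, MeOH/CH2Cl2, 0 °C → rt, 10 in excess (2 equiv, remainder recovered); then cat. I2, CH2Cl2, rt, daylight
Reagents that add atoms: none
Why: Wittig olefination of the semistabilised allylic ylide with one aldehyde group of the symmetric dial forms C11=C12 in the classical C15 + C10 polyene coupling, the excess of dial suppresses double olefination, and iodine-catalysed equilibration turns the 11Z (and any 9Z) isomer into the all-E aldehyde.

Step 9
Reactants: 13 (3R,6R)-3-hydroxy-12'-apo-ε-caroten-12'-al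
Product: 14 (3R,6R)-3-(tert-butyldimethylsilyloxy)-12'-apo-ε-caroten-12'-al
Conditions: TBSCl, imidazole, DMF, rt
Reagents that add atoms: tert-butyldimethylsilyl chloride, CC(C)(C)[Si](C)(C)Cl
Why: Standard silylation of the secondary alcohol; the silyl ether shields the ring allylic oxygen from the Grignard, hydride and low-valent titanium reagents to come.

Step 10
Reactants: 14 (3R,6R)-3-(tert-butyldimethylsilyloxy)-12'-apo-ε-caroten-12'-al; 15 ethynylmagnesium bromide; 16 1,1-dimethoxypropan-2-one
Product: 19 C30 yne-diol dimethyl acetal (C12'–OH, C11'≡C10', C9'–OH, C8' acetal; both new carbinol centres as mixtures), via bromomagnesium alkynolate 17 (not isolated), via alkynyl Grignard alkoxide 18 (not isolated)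
Conditions: 15 (0.5 M in THF) + 16 (1:1), THF, 0 °C → rt; EtMgBr (0.95 equiv per alkyne), rt → 40 °C; 14 (0.4 equiv), 0 °C → rt; aq. NH4Cl; silica with 1% Et3N
Reagents that add atoms: none
Why: Ethynylmagnesium bromide adds to the ketone carbonyl of 16 to give alkoxide 17 (C10'–C9' bond); EtMgBr, kept just short of one equivalent so that none survives, removes the remaining alkyne proton to give the C,O-dimagnesium species 18, which adds 1,2 to the aldehyde of 14 (C12'–C11' bond). The closest known reaction type is the sequential addition of an acetylenic carbinol Grignard (an alkoxide-bearing alkynylmagnesium halide) to a polyenal, long used in retinoid and carotenoid chain assembly. No ring is closed. The two new carbinol centres, C12' and C9', form without control and are deliberately left as mixtures, because both oxygens are excised in step 12. The step needs mono-addition of acetylene to the ketone and 1,2- rather than conjugate addition to the hexaenal: an equimolar amount of ketone at 0 °C in THF keeps the acetylene bis-Grignard from forming, hard alkynyl Grignards attack polyenals at the carbonyl carbon, and the acetal and silyl ether are inert.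

Step 11
Reactants: 19 C30 yne-diol dimethyl acetal
Product: 20 C30 (11'E)-ene-1,4-diol dimethyl acetal
Conditions: LiAlH4, THF, 0 °C → rt; aq. potassium sodium tartrate
Reagents that add atoms: none
Why: Hydroxyl-directed trans-hydroalumination of the propargylic diol (hydride delivered from the alkoxyaluminate) and protonolysis give the E-alkene; keeping the temperature low should avoid elimination to allenes, and the silyl ether and acetal do not react.

Step 12
Reactants: 20 C30 (11'E)-ene-1,4-diol dimethyl acetal
Product: 21 (3R,6R)-3-(tert-butyldimethylsilyloxy)-8'-apo-ε-caroten-8'-al dimethyl acetal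
Conditions: TiCl3/LiAlH4 (2:1), THF, 0 °C → rt, then 20, rt → 50 °C; aq. K2CO3
Reagents that add atoms: none
Why: Low-valent titanium reductive 1,4-elimination of a 2-ene-1,4-diol cleaves both C–O bonds through titanium alkoxides and shifts the alkene, so C12'=C11' and C10'=C9' form with the E,E diene expected to prevail and the carbinol configurations become irrelevant.

Step 13
Reactants: 21 (3R,6R)-3-(tert-butyldimethylsilyloxy)-8'-apo-ε-caroten-8'-al dimethyl acetal
Product: 22 (3R,6R)-3-(tert-butyldimethylsilyloxy)-8'-apo-ε-caroten-8'-al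
Conditions: PPTS, acetone/H2O, rt
Reagents that add atoms: water, O
Why: Acetal hydrolysis of a polyene-conjugated dimethyl acetal is very fast under buffered acid that leaves the silyl ether alone, and the 2-methyl-2-enal is most stable as the E isomer, so any 9'Z material should equilibrate under the acidic conditions.

Step 14
Reactants: 22 (3R,6R)-3-(tert-butyldimethylsilyloxy)-8'-apo-ε-caroten-8'-al
Product: 23 (3R,6R)-3-(tert-butyldimethylsilyloxy)-8'-apo-ε-caroten-8'-ol
Conditions: NaBH4, MeOH/THF, 0 °C
Reagents that add atoms: none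
Why: Borohydride 1,2-reduction of a polyenal to the allylic alcohol, as in the reduction of retinal to retinol, leaves the conjugated chain untouched.

Step 15
Reactants: 23 (3R,6R)-3-(tert-butyldimethylsilyloxy)-8'-apo-ε-caroten-8'-ol
Product: 24 (3R,6R)-3-hydroxy-8'-apo-ε-caroten-8'-ol (CNP0292981.1)
Conditions: TBAF, THF, 0 °C → rt
Reagents that add atoms: none
Why: Fluoride-mediated Si–O cleavage runs under non-acidic conditions that the acid-sensitive ring allylic alcohol and the polyene tolerate, so C3 and C6 stay as set.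

**Compound list**

1 | α-ionone, racemic; (E)-4-(2,6,6-trimethylcyclohex-2-en-1-yl)but-3-en-2-one | CC1=CCCC(C)(C)C1/C=C/C(C)=O | starting material
2 | α-ionone ethylene ketal, racemic; 2-methyl-2-[(E)-2-(2,6,6-trimethylcyclohex-2-en-1-yl)ethenyl]-1,3-dioxolane | CC1=CCCC(C)(C)C1/C=C/C2(C)OCCO2 | intermediate
3 | 3-oxo-α-ionone ethylene ketal, racemic; 3,5,5-trimethyl-4-[(E)-2-(2-methyl-1,3-dioxolan-2-yl)ethenyl]cyclohex-2-en-1-one | CC1=CC(=O)CC(C)(C)C1/C=C/C2(C)OCCO2 | intermediate
4 | rac-(3R*,6R*)-3-hydroxy-α-ionone ethylene ketal (3,6-trans racemate, one enantiomer drawn) | CC1=C[C@H](O)CC(C)(C)[C@H]1/C=C/C2(C)OCCO2 | intermediate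
5 | (3R,6R)-3-hydroxy-α-ionone ethylene ketal; (1R,4R)-3,5,5-trimethyl-4-[(E)-2-(2-methyl-1,3-dioxolan-2-yl)ethenyl]cyclohex-2-en-1-ol | CC1=C[C@H](O)CC(C)(C)[C@H]1/C=C/C2(C)OCCO2 | intermediate
6 | (3R,6R)-3-hydroxy-α-ionone; (E)-4-[(1R,4R)-4-hydroxy-2,6,6-trimethylcyclohex-2-en-1-yl]but-3-en-2-one | CC1=C[C@H](O)CC(C)(C)[C@H]1/C=C/C(C)=O | intermediate
7 | vinylmagnesium bromide | C=C[Mg]Br | starting material
8 | (3R,6R)-3-hydroxy-9-vinyl-α-ionol; (1R,4R)-4-[(1E)-3-hydroxy-3-methylpenta-1,4-dien-1-yl]-3,5,5-trimethylcyclohex-2-en-1-ol, C9 epimers | CC1=C[C@H](O)CC(C)(C)[C@H]1/C=C/C(C)(O)C=C | intermediate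
9 | [(2E,4E)-5-[(1R,4R)-4-hydroxy-2,6,6-trimethylcyclohex-2-en-1-yl]-3-methylpenta-2,4-dien-1-yl]triphenylphosphonium bromide | CC1=C[C@H](O)CC(C)(C)[C@H]1/C=C/C(C)=C/C[P+](c2ccccc2)(c2ccccc2)c2ccccc2.[Br-] | intermediate
10 | (2E,4E,6E)-2,7-dimethylocta-2,4,6-trienedial (C10 dial) | O=C/C(C)=C/C=C/C=C(C)/C=O | starting material
11 | phosphorus ylide of 9 (C11 ylide carbon) | CC1=C[C@H](O)CC(C)(C)[C@H]1/C=C/C(C)=C/C=P(c2ccccc2)(c2ccccc2)c2ccccc2 | intermediate
12 | (11Z)-(3R,6R)-3-hydroxy-12'-apo-ε-caroten-12'-al | CC1=C[C@H](O)CC(C)(C)[C@H]1/C=C/C(C)=C/C=C\C(C)=C\C=C\C=C(/C)C=O | intermediate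
13 | (3R,6R)-3-hydroxy-12'-apo-ε-caroten-12'-al, all-E | CC1=C[C@H](O)CC(C)(C)[C@H]1/C=C/C(C)=C/C=C/C(C)=C/C=C/C=C(C)/C=O | intermediate
14 | (3R,6R)-3-(tert-butyldimethylsilyloxy)-12'-apo-ε-caroten-12'-al | CC1=C[C@H](O[Si](C)(C)C(C)(C)C)CC(C)(C)[C@H]1/C=C/C(C)=C/C=C/C(C)=C/C=C/C=C(C)/C=O | intermediate
15 | ethynylmagnesium bromide | C#C[Mg]Br | starting material
16 | 1,1-dimethoxypropan-2-one | CC(=O)C(OC)OC | starting material
17 | bromomagnesium 1,1-dimethoxy-2-methylbut-3-yn-2-olate | C#CC(C)(O[Mg]Br)C(OC)OC | intermediate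
18 | C,O-bis(bromomagnesium) derivative of 1,1-dimethoxy-2-methylbut-3-yn-2-ol (alkynyl Grignard alkoxide) | Br[Mg]C#CC(C)(O[Mg]Br)C(OC)OC | intermediate
19 | C30 yne-diol dimethyl acetal: silyl ether 14 extended at C12' by C(OH)–C≡C–C(CH3)(OH)–CH(OCH3)2; (3R,6R), C12' and C9' unassigned mixtures | CC1=C[C@H](O[Si](C)(C)C(C)(C)C)CC(C)(C)[C@H]1/C=C/C(C)=C/C=C/C(C)=C/C=C/C=C(C)/C(O)C#CC(C)(O)C(OC)OC | intermediate
20 | C30 (11'E)-ene-1,4-diol dimethyl acetal; (3R,6R), C12' and C9' unassigned mixtures | CC1=C[C@H](O[Si](C)(C)C(C)(C)C)CC(C)(C)[C@H]1/C=C/C(C)=C/C=C/C(C)=C/C=C/C=C(C)/C(O)/C=C/C(C)(O)C(OC)OC | intermediate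
21 | (3R,6R)-3-(tert-butyldimethylsilyloxy)-8'-apo-ε-caroten-8'-al dimethyl acetal, all-E | CC1=C[C@H](O[Si](C)(C)C(C)(C)C)CC(C)(C)[C@H]1/C=C/C(C)=C/C=C/C(C)=C/C=C/C=C(C)/C=C/C=C(\C)C(OC)OC | intermediate
22 | (3R,6R)-3-(tert-butyldimethylsilyloxy)-8'-apo-ε-caroten-8'-al, all-E | CC1=C[C@H](O[Si](C)(C)C(C)(C)C)CC(C)(C)[C@H]1/C=C/C(C)=C/C=C/C(C)=C/C=C/C=C(C)/C=C/C=C(\C)C=O | intermediate
23 | (3R,6R)-3-(tert-butyldimethylsilyloxy)-8'-apo-ε-caroten-8'-ol, all-E | CC1=C[C@H](O[Si](C)(C)C(C)(C)C)CC(C)(C)[C@H]1/C=C/C(C)=C/C=C/C(C)=C/C=C/C=C(C)/C=C/C=C(\C)CO | intermediate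
24 | (3R,6R)-3-hydroxy-8'-apo-ε-caroten-8'-ol, all-E (CNP0292981.1) | CC1=C[C@H](O)CC(C)(C)[C@H]1/C=C/C(C)=C/C=C/C(C)=C/C=C/C=C(C)/C=C/C=C(\C)CO | target

**Step count**

Total steps: 15. Longest linear sequence: 15 steps, from α-ionone 1 to target 24; compounds 7, 10, 15 and 16 are purchased.

**Steps most likely to fail, with fallbacks**

1. Step 12 (titanium-mediated reductive elimination). The second C–O cleavage may lag behind the first, the long polyenyl radical may couple or be over-reduced, and Lewis-acidic titanium chlorides may ionise the acetal; each would erode the diene. The fallback gives up the deoxygenation and builds the same terminus by olefination; it sets out from aldehyde 14 and returns at alcohol 23. Ethyl tiglate is brominated at the γ-methyl group (NBS, cat. AIBN, PhCF3, reflux) to ethyl (E)-4-bromo-2-methylbut-2-enoate F1. An Arbuzov reaction with P(OEt)3 gives ethyl (E)-4-(diethoxyphosphoryl)-2-methylbut-2-enoate F2. Its anion (NaH, THF, 0 °C) olefinates 14 in a Horner–Wadsworth–Emmons reaction to ethyl (3R,6R)-3-(tert-butyldimethylsilyloxy)-8'-apo-ε-caroten-8'-oate F3. Reduction with i-Bu2AlH at −78 °C then delivers 23, and step 15 follows as planned.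

2. Step 7 (phosphonium salt formation). Under the acidic SN1' conditions the ring allylic alcohol may also ionise (epimerisation or substitution at C3), and the pentadienyl cation may lose the C6 proton to give retro-type polyenes. The fallback builds the C15 unit under neutral or basic conditions on the silyl ether; it sets out from 6 and returns at 14, so step 9 is not needed. Ketone 6 is silylated (TBSCl, imidazole, DMF) to (3R,6R)-3-(tert-butyldimethylsilyloxy)-α-ionone F4. A Horner–Wadsworth–Emmons reaction with triethyl phosphonoacetate (NaH, THF) gives ethyl (2E,4E)-(3R,6R)-3-(tert-butyldimethylsilyloxy)-α-ionylideneacetate F5, the 9E isomer being separated. Reduction with i-Bu2AlH gives the C15 allylic alcohol F6, CBr4/PPh3 gives the C15 allylic bromide F7, and an Arbuzov reaction with P(OEt)3 gives the C15 diethyl phosphonate F8. Its anion (KOtBu, THF, −30 °C) olefinates one aldehyde group of dial 10 and gives 14 directly.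

3. Step 3 (ketone reduction). Facial selectivity may be poor in the unwanted sense, with hydride arriving mainly on the face that leads to the cis carbinol, which would starve the route. The fallback corrects the carbinol configuration by inversion; it sets out from 3 and returns at 4. The cis racemate, rac-(3S*,6R*)-3-hydroxy-α-ionone ethylene ketal F9, is taken as the by-product of step 3 or made on purpose from 3 with a bulky hydride such as LiBH(s-Bu)3. Mitsunobu inversion (4-nitrobenzoic acid, PPh3, DIAD, THF, 0 °C) gives the trans 4-nitrobenzoate F10, and methanolysis (K2CO3, MeOH) gives 4.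

**Further compounds**

F1 | step 12 | ethyl (E)-4-bromo-2-methylbut-2-enoate | CCOC(=O)/C(C)=C/CBr
F2 | step 12 | ethyl (E)-4-(diethoxyphosphoryl)-2-methylbut-2-enoate | CCOC(=O)/C(C)=C/CP(=O)(OCC)OCC
F3 | step 12 | ethyl (3R,6R)-3-(tert-butyldimethylsilyloxy)-8'-apo-ε-caroten-8'-oate | CC1=C[C@H](O[Si](C)(C)C(C)(C)C)CC(C)(C)[C@H]1/C=C/C(C)=C/C=C/C(C)=C/C=C/C=C(C)/C=C/C=C(\C)C(=O)OCC
F4 | step 7 | (3R,6R)-3-(tert-butyldimethylsilyloxy)-α-ionone | CC1=C[C@H](O[Si](C)(C)C(C)(C)C)CC(C)(C)[C@H]1/C=C/C(C)=O
F5 | step 7 | ethyl (2E,4E)-5-[(1R,4R)-4-(tert-butyldimethylsilyloxy)-2,6,6-trimethylcyclohex-2-en-1-yl]-3-methylpenta-2,4-dienoate | CC1=C[C@H](O[Si](C)(C)C(C)(C)C)CC(C)(C)[C@H]1/C=C/C(C)=C/C(=O)OCC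
F6 | step 7 | (2E,4E)-5-[(1R,4R)-4-(tert-butyldimethylsilyloxy)-2,6,6-trimethylcyclohex-2-en-1-yl]-3-methylpenta-2,4-dien-1-ol | CC1=C[C@H](O[Si](C)(C)C(C)(C)C)CC(C)(C)[C@H]1/C=C/C(C)=C/CO
F7 | step 7 | (2E,4E)-1-bromo-5-[(1R,4R)-4-(tert-butyldimethylsilyloxy)-2,6,6-trimethylcyclohex-2-en-1-yl]-3-methylpenta-2,4-diene | CC1=C[C@H](O[Si](C)(C)C(C)(C)C)CC(C)(C)[C@H]1/C=C/C(C)=C/CBr
F8 | step 7 | diethyl [(2E,4E)-5-[(1R,4R)-4-(tert-butyldimethylsilyloxy)-2,6,6-trimethylcyclohex-2-en-1-yl]-3-methylpenta-2,4-dien-1-yl]phosphonate | CC1=C[C@H](O[Si](C)(C)C(C)(C)C)CC(C)(C)[C@H]1/C=C/C(C)=C/CP(=O)(OCC)OCC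
F9 | step 3 | rac-(3S*,6R*)-3-hydroxy-α-ionone ethylene ketal (3,6-cis racemate, one enantiomer drawn) | CC1=C[C@@H](O)CC(C)(C)[C@H]1/C=C/C2(C)OCCO2
F10 | step 3 | rac-(3R*,6R*)-3-(4-nitrobenzoyloxy)-α-ionone ethylene ketal (3,6-trans racemate, one enantiomer drawn) | CC1=C[C@H](OC(=O)c2ccc(cc2)[N+](=O)[O-])CC(C)(C)[C@H]1/C=C/C3(C)OCCO3
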